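**Plan**
- Feature: in the aryl ring (C1' benzofuran-2-yl, C2' prenyl, C3' OH, C4' H, C5' OMe, C6' prenyl) the oxygens on C3' and C5' are meta, with the only ring hydrogen (C4'–H) between them. This is the resorcinol monoester pattern obtained when CO is inserted between the two ends of a 3-acyloxy-1,4-enyne that has a terminal alkyne.
- Retrosynthesis: methyl, pivaloyl and silyl groups are removed, then C4'–C5' and C5'–C6' are cut (C5' = CO), unfolding the benzene ring to enyne pivalate 21. Compound 21 is cut at the carbinol–ethynyl bond and at the ketone–vinyl bond; the vinyl metal goes back to an alkyne, the alkyne to a prenyl–alkynyl bond and an acetyl group, and the furan ring to 2,4-dihydroxybenzaldehyde and chloroacetone.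
- Forward: the furan ring closes first (step 2), the C2 side chain is grown linearly (alkyne, skipped enyne, vinylstannane, enone, enyne ester), and the benzene ring closes in step 10, followed by O-methylation and a one-pot deprotection.
- Stereochemistry: the target has no stereocentre. The only controlled element is the trisubstituted alkene of 21, set by syn-hydrostannation (step 5) and kept through tin–lithium exchange; the racemic carbinol centre disappears on aromatisation.

Key step: step 10

Remark: the alkene geometry (prenyl CH2 cis to the benzofuran, trans to the tin, carbonyl or carbinol carbon) is the same in 12, 16, 17, 19, 20 and 21. It reads (E) in 12, 17 and 21 and (Z) in 16, 19 and 20 only because the CIP ranking of the geminal groups changes.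

Step 1
Reactants: 1 2,4-dihydroxybenzaldehyde
Product: 2 2-hydroxy-4-[(triisopropylsilyl)oxy]benzaldehyde
Conditions: TIPSCl (1.05 equiv), imidazole, CH2Cl2, 0 °C to rt
Reagents that add atoms: triisopropylsilyl chloride, CC(C)[Si](Cl)(C(C)C)C(C)C
Why: Regioselective O-silylation, because the 4-hydroxyl is the more acidic, unchelated phenol while the 2-hydroxyl is held in a hydrogen bond to the aldehyde.

Step 2
Reactants: 2 2-hydroxy-4-[(triisopropylsilyl)oxy]benzaldehyde; 3 chloroacetone
Product: 5 1-{6-[(triisopropylsilyl)oxy]-1-benzofuran-2-yl}ethan-1-one, via aryloxyacetone 4 (not isolated)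
Conditions: K2CO3, MeCN, 70 °C
Reagents that add atoms: none
Why: Rap–Stoermer benzofuran synthesis, in which O-alkylation of the phenol by the α-chloroketone is followed by intramolecular aldol condensation onto the aldehyde and dehydration, closing the furan ring with the acetyl group at C2 and the silyloxy group at C6.

Step 3
Reactants: 5 1-{6-[(triisopropylsilyl)oxy]-1-benzofuran-2-yl}ethan-1-one
Product: 8 2-ethynyl-6-[(triisopropylsilyl)oxy]-1-benzofuran, via lithium enolate 6 (not isolated), via enol phosphate 7 (not isolated)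
Conditions: LiN(iPr)2 (1.1 equiv), THF, –78 °C; ClP(O)(OEt)2, –78 °C to rt; then LiN(iPr)2 (2.3 equiv), THF, –78 °C to rt; aqueous NH4Cl
Reagents that add atoms: none
Why: Standard conversion of an aryl methyl ketone into a terminal alkyne by O-phosphorylation of the kinetic enolate and base-induced β-elimination of diethyl phosphate, the resulting acetylide being protonated on work-up.

Step 4
Reactants: 8 2-ethynyl-6-[(triisopropylsilyl)oxy]-1-benzofuran; 9 prenyl bromide (1-bromo-3-methylbut-2-ene)
Product: 11 2-(5-methylhex-4-en-1-yn-1-yl)-6-[(triisopropylsilyl)oxy]-1-benzofuran, via alkynylmagnesium bromide 10 (not isolated)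
Conditions: EtMgBr (1.0 equiv), THF, 0 °C to rt; CuBr·SMe2 (10 mol%), then 9, 50 °C
Reagents that add atoms: none
Why: Copper-catalysed coupling of an alkynyl Grignard reagent with a primary allylic bromide gives the skipped 1,4-enyne, attack at the unsubstituted CH2 terminus of prenyl bromide being the usual course and the aryl silyl ether being inert to the base.

Step 5
Reactants: 11 2-(5-methylhex-4-en-1-yn-1-yl)-6-[(triisopropylsilyl)oxy]-1-benzofuran
Product: 12 tributyl[(1E)-5-methyl-1-{6-[(triisopropylsilyl)oxy]-1-benzofuran-2-yl}hexa-1,4-dien-1-yl]stannane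
Conditions: Bu3SnH (slow addition), PdCl2(PPh3)2 (3 mol%), THF, 0 °C to rt
Reagents that add atoms: tributyltin hydride, CCCC[SnH](CCCC)CCCC
Why: Palladium-catalysed hydrostannation is a syn addition in which hydride goes to the alkyne carbon remote from the aryl group, so tin is expected on the benzofuranyl-bearing carbon (helped by the flanking ring oxygen, as with ortho-substituted arylalkynes) and the CH2 group ends up cis to the benzofuran.

Step 6
Reactants: 13 4-methylpent-3-enoic acid
Product: 15 N-methoxy-N,4-dimethylpent-3-enamide, via acyl imidazole 14 (not isolated)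
Conditions: 1,1'-carbonyldiimidazole, CH2Cl2, 0 °C to rt; MeNHOMe·HCl, rt
Reagents that add atoms: N,O-dimethylhydroxylamine hydrochloride, Cl.CNOC
Why: Weinreb amide formation through the acyl imidazole needs no added base, so the β,γ-double bond should not move into conjugation.

Step 7
Reactants: 12 tributyl[(1E)-5-methyl-1-{6-[(triisopropylsilyl)oxy]-1-benzofuran-2-yl}hexa-1,4-dien-1-yl]stannane; 15 N-methoxy-N,4-dimethylpent-3-enamide
Product: 17 (6E)-2,10-dimethyl-6-{6-[(triisopropylsilyl)oxy]-1-benzofuran-2-yl}undeca-2,6,9-trien-5-one, via vinyllithium 16 (not isolated)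
Conditions: n-BuLi (1.0 equiv), THF, –78 °C; then 15, –78 to –40 °C; aqueous NH4Cl
Reagents that add atoms: none
Why: Tin–lithium exchange of an α-aryl vinylstannane is fast at –78 °C and retains the alkene geometry, and the vinyllithium adds only once to the amide because the chelated tetrahedral adduct survives until work-up (Weinreb ketone synthesis).

Step 8
Reactants: 17 (6E)-2,10-dimethyl-6-{6-[(triisopropylsilyl)oxy]-1-benzofuran-2-yl}undeca-2,6,9-trien-5-one; 18 ethynylmagnesium bromide
Product: 19 racemic (6Z)-5-ethynyl-2,10-dimethyl-6-{6-[(triisopropylsilyl)oxy]-1-benzofuran-2-yl}undeca-2,6,9-trien-5-ol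
Conditions: HC≡CMgBr (2 equiv), LaCl3·2LiCl (1 equiv), THF, –78 to 0 °C; aqueous NH4Cl
Reagents that add atoms: none
Why: Grignard 1,2-addition to the ketone, with LaCl3·2LiCl added to raise carbonyl electrophilicity and suppress enolisation of the acidic β,γ-unsaturated CH2, gives the tertiary propargylic alcohol as a racemate, which suffices because this carbon becomes aromatic C2'.

Step 9
Reactants: 19 racemic (6Z)-5-ethynyl-2,10-dimethyl-6-{6-[(triisopropylsilyl)oxy]-1-benzofuran-2-yl}undeca-2,6,9-trien-5-ol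
Product: 21 racemic (6E)-5-ethynyl-2,10-dimethyl-6-{6-[(triisopropylsilyl)oxy]-1-benzofuran-2-yl}undeca-2,6,9-trien-5-yl 2,2-dimethylpropanoate, via lithium alkoxide 20 (not isolated)
Conditions: LiN(SiMe3)2 (1.05 equiv), THF, –78 °C; PivCl, –78 to 0 °C
Reagents that add atoms: pivaloyl chloride, CC(C)(C)C(=O)Cl
Why: O-acylation of a hindered tertiary alcohol through its lithium alkoxide is standard, and the lithium counterion and low temperature are chosen so that the 3-oxido-1,5-diene does not undergo an anionic oxy-Cope rearrangement.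

Step 10
Reactants: 21 racemic (6E)-5-ethynyl-2,10-dimethyl-6-{6-[(triisopropylsilyl)oxy]-1-benzofuran-2-yl}undeca-2,6,9-trien-5-yl 2,2-dimethylpropanoate; 22 carbon monoxide
Product: 24 5-hydroxy-2,4-bis(3-methylbut-2-en-1-yl)-3-{6-[(triisopropylsilyl)oxy]-1-benzofuran-2-yl}phenyl 2,2-dimethylpropanoate, via cyclohexadienone 23 (not isolated)
Conditions: [RhCl(CO)2]2 (5 mol%), CO (80 atm), CH2Cl2, 80 °C, autoclave
Reagents that add atoms: none
Why: Monovalent rhodium binds the terminal alkyne of 21, the pivalate carbonyl oxygen attacks the internal alkyne carbon and the ester shifts 1,2 (Rautenstrauch-type), leaving a rhodium vinylcarbene at the former terminal carbon (future C4'–H) that is conjugated through the new C3'=C2' bond with the C1'=C6' alkene. Carbon monoxide is taken up at the carbene carbon to form C4'–C5' (a dienylketene or its acyl-rhodacycle equivalent), and the six-membered carbocycle closes at C5'–C6' by 6π electrocyclisation of that ketene (equivalently C–C reductive elimination from the rhodacycle), giving cyclohexa-2,4-dienone 23, which tautomerises to phenol 24. The closest known reaction is the rhodium-catalysed [5+1] carbonylative cycloaddition of 3-acyloxy-1,4-enynes to resorcinol monoesters, applied here to a tertiary ester with a fully substituted diene. No stereocentre is created, since the racemic carbinol carbon becomes aromatic C2' and the sp3 carbon of 23 is lost on tautomerisation. The step needs 1,2- rather than 1,3-acyloxy migration, which the terminal alkyne secures, and capture of the carbene by CO rather than by a pendant prenyl alkene, which the CO pressure and the conjugated, pre-organised diene should secure. The (E) alkene puts hydrogen rather than CH2 on the inner face of the s-cis dienyl system so that closure at C6' is unhindered, and the migrated ester and the new free OH keep the two oxygens chemically distinct for the methylation that follows.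

Step 11
Reactants: 24 5-hydroxy-2,4-bis(3-methylbut-2-en-1-yl)-3-{6-[(triisopropylsilyl)oxy]-1-benzofuran-2-yl}phenyl 2,2-dimethylpropanoate
Product: 25 5-methoxy-2,4-bis(3-methylbut-2-en-1-yl)-3-{6-[(triisopropylsilyl)oxy]-1-benzofuran-2-yl}phenyl 2,2-dimethylpropanoate
Conditions: MeI, K2CO3, acetone, 40 °C
Reagents that add atoms: iodomethane, CI
Why: Williamson methylation of the only free phenol fixes OMe at C5', the hindered aryl pivalate and the aryl silyl ether being stable to carbonate in anhydrous acetone.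

Step 12
Reactants: 25 5-methoxy-2,4-bis(3-methylbut-2-en-1-yl)-3-{6-[(triisopropylsilyl)oxy]-1-benzofuran-2-yl}phenyl 2,2-dimethylpropanoate
Product: 27 2-[3-hydroxy-5-methoxy-2,6-bis(3-methylbut-2-en-1-yl)phenyl]-1-benzofuran-6-ol (CNP0324103.0), via phenol pivalate 26 (not isolated)
Conditions: Bu4NF (1.2 equiv), THF, 0 °C; then NaOMe, MeOH (degassed), rt; AcOH
Reagents that add atoms: none
Why: Fluoride cleaves the aryl silyl ether and methoxide then removes the aryl pivalate by transesterification, both standard deprotections run without acid so that the prenyl groups cannot cyclise onto the neighbouring phenol.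

**Compound list**
1 | 2,4-dihydroxybenzaldehyde | O=Cc1ccc(O)cc1O | starting material
2 | 2-hydroxy-4-[(triisopropylsilyl)oxy]benzaldehyde | O=Cc1ccc(O[Si](C(C)C)(C(C)C)C(C)C)cc1O | intermediate
3 | chloroacetone | CC(=O)CCl | starting material
4 | 2-(2-oxopropoxy)-4-[(triisopropylsilyl)oxy]benzaldehyde | CC(=O)COc1cc(O[Si](C(C)C)(C(C)C)C(C)C)ccc1C=O | intermediate (not isolated)
5 | 1-{6-[(triisopropylsilyl)oxy]-1-benzofuran-2-yl}ethan-1-one | CC(=O)c1cc2ccc(O[Si](C(C)C)(C(C)C)C(C)C)cc2o1 | intermediate
6 | lithium 1-{6-[(triisopropylsilyl)oxy]-1-benzofuran-2-yl}ethen-1-olate | [Li]OC(=C)c1cc2ccc(O[Si](C(C)C)(C(C)C)C(C)C)cc2o1 | intermediate (not isolated)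
7 | diethyl 1-{6-[(triisopropylsilyl)oxy]-1-benzofuran-2-yl}ethenyl phosphate | C=C(OP(=O)(OCC)OCC)c1cc2ccc(O[Si](C(C)C)(C(C)C)C(C)C)cc2o1 | intermediate (not isolated)
8 | 2-ethynyl-6-[(triisopropylsilyl)oxy]-1-benzofuran | C#Cc1cc2ccc(O[Si](C(C)C)(C(C)C)C(C)C)cc2o1 | intermediate
9 | prenyl bromide (1-bromo-3-methylbut-2-ene) | CC(C)=CCBr | starting material
10 | ({6-[(triisopropylsilyl)oxy]-1-benzofuran-2-yl}ethynyl)magnesium bromide | Br[Mg]C#Cc1cc2ccc(O[Si](C(C)C)(C(C)C)C(C)C)cc2o1 | intermediate (not isolated)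
11 | 2-(5-methylhex-4-en-1-yn-1-yl)-6-[(triisopropylsilyl)oxy]-1-benzofuran | CC(C)=CCC#Cc1cc2ccc(O[Si](C(C)C)(C(C)C)C(C)C)cc2o1 | intermediate
12 | tributyl[(1E)-5-methyl-1-{6-[(triisopropylsilyl)oxy]-1-benzofuran-2-yl}hexa-1,4-dien-1-yl]stannane (Sn cis to H) | CCCC[Sn](CCCC)(CCCC)/C(=C/CC=C(C)C)c1cc2ccc(O[Si](C(C)C)(C(C)C)C(C)C)cc2o1 | intermediate
13 | 4-methylpent-3-enoic acid | CC(C)=CCC(=O)O | starting material
14 | 1-(1H-imidazol-1-yl)-4-methylpent-3-en-1-one | CC(C)=CCC(=O)n1ccnc1 | intermediate (not isolated)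
15 | N-methoxy-N,4-dimethylpent-3-enamide | CC(C)=CCC(=O)N(C)OC | intermediate
16 | [(1Z)-5-methyl-1-{6-[(triisopropylsilyl)oxy]-1-benzofuran-2-yl}hexa-1,4-dien-1-yl]lithium (Li cis to H) | [Li]/C(=C/CC=C(C)C)c1cc2ccc(O[Si](C(C)C)(C(C)C)C(C)C)cc2o1 | intermediate (not isolated)
17 | (6E)-2,10-dimethyl-6-{6-[(triisopropylsilyl)oxy]-1-benzofuran-2-yl}undeca-2,6,9-trien-5-one | CC(C)=CCC(=O)/C(=C/CC=C(C)C)c1cc2ccc(O[Si](C(C)C)(C(C)C)C(C)C)cc2o1 | intermediate
18 | ethynylmagnesium bromide | C#C[Mg]Br | starting material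
19 | racemic (6Z)-5-ethynyl-2,10-dimethyl-6-{6-[(triisopropylsilyl)oxy]-1-benzofuran-2-yl}undeca-2,6,9-trien-5-ol | C#CC(O)(CC=C(C)C)/C(=C/CC=C(C)C)c1cc2ccc(O[Si](C(C)C)(C(C)C)C(C)C)cc2o1 | intermediate
20 | lithium alkoxide of 19 (racemic, 6Z) | [Li]OC(C#C)(CC=C(C)C)/C(=C/CC=C(C)C)c1cc2ccc(O[Si](C(C)C)(C(C)C)C(C)C)cc2o1 | intermediate (not isolated)
21 | racemic (6E)-5-ethynyl-2,10-dimethyl-6-{6-[(triisopropylsilyl)oxy]-1-benzofuran-2-yl}undeca-2,6,9-trien-5-yl 2,2-dimethylpropanoate | C#CC(OC(=O)C(C)(C)C)(CC=C(C)C)/C(=C/CC=C(C)C)c1cc2ccc(O[Si](C(C)C)(C(C)C)C(C)C)cc2o1 | intermediate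
22 | carbon monoxide | [C-]#[O+] | starting material
23 | racemic 4,6-bis(3-methylbut-2-en-1-yl)-3-oxo-5-{6-[(triisopropylsilyl)oxy]-1-benzofuran-2-yl}cyclohexa-1,5-dien-1-yl 2,2-dimethylpropanoate | O=C1C=C(OC(=O)C(C)(C)C)C(CC=C(C)C)=C(c2cc3ccc(O[Si](C(C)C)(C(C)C)C(C)C)cc3o2)C1CC=C(C)C | intermediate (not isolated)
24 | 5-hydroxy-2,4-bis(3-methylbut-2-en-1-yl)-3-{6-[(triisopropylsilyl)oxy]-1-benzofuran-2-yl}phenyl 2,2-dimethylpropanoate | Oc1cc(OC(=O)C(C)(C)C)c(CC=C(C)C)c(-c2cc3ccc(O[Si](C(C)C)(C(C)C)C(C)C)cc3o2)c1CC=C(C)C | intermediate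
25 | 5-methoxy-2,4-bis(3-methylbut-2-en-1-yl)-3-{6-[(triisopropylsilyl)oxy]-1-benzofuran-2-yl}phenyl 2,2-dimethylpropanoate | COc1cc(OC(=O)C(C)(C)C)c(CC=C(C)C)c(-c2cc3ccc(O[Si](C(C)C)(C(C)C)C(C)C)cc3o2)c1CC=C(C)C | intermediate
26 | 3-(6-hydroxy-1-benzofuran-2-yl)-5-methoxy-2,4-bis(3-methylbut-2-en-1-yl)phenyl 2,2-dimethylpropanoate | COc1cc(OC(=O)C(C)(C)C)c(CC=C(C)C)c(-c2cc3ccc(O)cc3o2)c1CC=C(C)C | intermediate (not isolated)
27 | 2-[3-hydroxy-5-methoxy-2,6-bis(3-methylbut-2-en-1-yl)phenyl]-1-benzofuran-6-ol | COc1cc(O)c(CC=C(C)C)c(-c2cc3ccc(O)cc3o2)c1CC=C(C)C | target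

**Step count and risks**
Total: 12 steps. Longest linear sequence: 11 steps (steps 1–5 and 7–12 from compound 1); step 6 is a one-step branch.

The three steps most likely to fail:

1. Step 10. The tertiary, doubly activated ester may ionise and lose pivalic acid, the ester may shift 1,3 to an allenyl ester, or the carbene may be intercepted by a prenyl alkene before CO is taken up. The fallback sets out from alcohol 19 and returns at target 27. Lithium alkoxide 20 would be acylated with 4-(dimethylamino)benzoyl chloride to the racemic (6E)-enyne 4-(dimethylamino)benzoate F1. Its more nucleophilic carbonyl oxygen is known to speed the 1,2-shift in rhodium-catalysed reactions of such enynes. Carbonylation with a cationic monovalent rhodium catalyst ([Rh(cod)2]BF4, P[OCH(CF3)2]3, CO, CH2Cl2) should give 5-hydroxy-2,4-bis(3-methylbut-2-en-1-yl)-3-{6-[(triisopropylsilyl)oxy]-1-benzofuran-2-yl}phenyl 4-(dimethylamino)benzoate F2. Mitsunobu methylation (MeOH, PPh3, diisopropyl azodicarboxylate), chosen so that the amino group is not quaternised, would give the methyl ether F3. Bu4NF and then NaOMe in MeOH, by way of the desilylated benzoate F4, would lead to 27.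

2. Step 5. Hydride may be delivered to the alkyne carbon next to the benzofuran, putting tin on the wrong carbon, or a palladium hydride may isomerise the skipped enyne. The fallback sets out from ketone 5 and returns at ketone 17, bypassing 8, 11 and 12. Lithium enolate 6 would be alkylated with prenyl bromide 9 (THF, –78 to 0 °C) to 5-methyl-1-{6-[(triisopropylsilyl)oxy]-1-benzofuran-2-yl}hex-4-en-1-one F5. Condensation with 2,4,6-triisopropylbenzenesulfonohydrazide would give the (E)-sulfonylhydrazone F6. A Shapiro reaction (n-BuLi, 2.1 equiv, THF, –78 to 0 °C) can deprotonate only the single α-CH2, so vinyllithium 16 forms regiospecifically, with the cis relation of aryl and CH2 that is usual for acyclic hydrazones. Acylation with amide 15 at –78 °C then gives 17.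

3. Step 8. The basic acetylide may deprotonate the CH2 between carbonyl and alkene, returning ketone or its conjugated isomer. The fallback sets out from stannane 12 and returns at alcohol 19; it introduces the alkyne first and the prenyl group last, so the ketone that is attacked cannot enolise. Vinyllithium 16 would be acylated with N-methoxy-N-methyl-3-(trimethylsilyl)prop-2-ynamide F7 (made from commercial 3-(trimethylsilyl)propiolic acid as in step 6) to the (4E)-ynone F8. Prenylbarium chloride F9 (from prenyl chloride and activated barium, itself made from BaI2 and lithium biphenylide, THF, –78 °C) adds to carbonyl groups at its unsubstituted CH2 terminus and should give the racemic (6Z) silylalkynyl carbinol F10. K2CO3 in MeOH at 0 °C removes the alkynyl silyl group and gives 19.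

**Further compounds**
F1 | step 10 | racemic (6E)-5-ethynyl-2,10-dimethyl-6-{6-[(triisopropylsilyl)oxy]-1-benzofuran-2-yl}undeca-2,6,9-trien-5-yl 4-(dimethylamino)benzoate | C#CC(OC(=O)c1ccc(N(C)C)cc1)(CC=C(C)C)/C(=C/CC=C(C)C)c1cc2ccc(O[Si](C(C)C)(C(C)C)C(C)C)cc2o1
F2 | step 10 | 5-hydroxy-2,4-bis(3-methylbut-2-en-1-yl)-3-{6-[(triisopropylsilyl)oxy]-1-benzofuran-2-yl}phenyl 4-(dimethylamino)benzoate | Oc1cc(OC(=O)c2ccc(N(C)C)cc2)c(CC=C(C)C)c(-c2cc3ccc(O[Si](C(C)C)(C(C)C)C(C)C)cc3o2)c1CC=C(C)C
F3 | step 10 | 5-methoxy-2,4-bis(3-methylbut-2-en-1-yl)-3-{6-[(triisopropylsilyl)oxy]-1-benzofuran-2-yl}phenyl 4-(dimethylamino)benzoate | COc1cc(OC(=O)c2ccc(N(C)C)cc2)c(CC=C(C)C)c(-c2cc3ccc(O[Si](C(C)C)(C(C)C)C(C)C)cc3o2)c1CC=C(C)C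
F4 | step 10 | 3-(6-hydroxy-1-benzofuran-2-yl)-5-methoxy-2,4-bis(3-methylbut-2-en-1-yl)phenyl 4-(dimethylamino)benzoate | COc1cc(OC(=O)c2ccc(N(C)C)cc2)c(CC=C(C)C)c(-c2cc3ccc(O)cc3o2)c1CC=C(C)C
F5 | step 5 | 5-methyl-1-{6-[(triisopropylsilyl)oxy]-1-benzofuran-2-yl}hex-4-en-1-one | CC(C)=CCCC(=O)c1cc2ccc(O[Si](C(C)C)(C(C)C)C(C)C)cc2o1
F6 | step 5 | N'-[(1E)-5-methyl-1-{6-[(triisopropylsilyl)oxy]-1-benzofuran-2-yl}hex-4-en-1-ylidene]-2,4,6-tri(propan-2-yl)benzenesulfonohydrazide | CC(C)=CCC/C(=N\NS(=O)(=O)c1c(C(C)C)cc(C(C)C)cc1C(C)C)c1cc2ccc(O[Si](C(C)C)(C(C)C)C(C)C)cc2o1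
F7 | step 8 | N-methoxy-N-methyl-3-(trimethylsilyl)prop-2-ynamide | C[Si](C)(C)C#CC(=O)N(C)OC
F8 | step 8 | (4E)-8-methyl-4-{6-[(triisopropylsilyl)oxy]-1-benzofuran-2-yl}-1-(trimethylsilyl)nona-4,7-dien-1-yn-3-one | C[Si](C)(C)C#CC(=O)/C(=C/CC=C(C)C)c1cc2ccc(O[Si](C(C)C)(C(C)C)C(C)C)cc2o1
F9 | step 8 | prenylbarium chloride | CC(C)=CC[Ba]Cl
F10 | step 8 | racemic (6Z)-2,10-dimethyl-6-{6-[(triisopropylsilyl)oxy]-1-benzofuran-2-yl}-5-[(trimethylsilyl)ethynyl]undeca-2,6,9-trien-5-ol | C[Si](C)(C)C#CC(O)(CC=C(C)C)/C(=C/CC=C(C)C)c1cc2ccc(O[Si](C(C)C)(C(C)C)C(C)C)cc2o1
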